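The maleimide ring is opened retrosynthetically at its C3=C4 double bond. C3 (carrying the 1-methylimidazol-5-yl ring) and C4 (carrying the 6-bromoindol-3-yl ring) each lie alpha to one of the two carbonyls C2 and C5 that share N1, so both can be generated as enolate carbons of a single acyclic diacylamine. A four-electron, iodide-relayed anodic oxidation of this bis-enolate should make the C3–C4 bond, close the five-membered imide ring and dehydrogenate it to the maleimide in one cell run. The precursor is the mixed imide of the two heteroarylacetic acids on a 2,4-dimethoxybenzyl nitrogen, with the indole nitrogen as Boc carbamate, so that one acid treatment finishes the synthesis.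

Key step: step 4

Remark on the chemistry: acid 1 is taken as the free acid. The commercial hydrochloride would need one extra equivalent of i-Pr2NEt in step 1. A lithium salt gets its own number only where it is the species that forms a new bond.

Design points:
- **N-substituent.** The imide nitrogen carries 2,4-dimethoxybenzyl because this group leaves in the same acid bath as Boc. Its ortho substituent also biases the imide rotamer needed for ring closure.
- **Base.** Step 4 removes four protons and four electrons overall, so the base is supplied in two charges.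
- **Cell.** The cell is divided because the aryl bromide, iodine and the maleimide are all reducible at a cathode.
- **Stereochemistry.** The target has no stereocentre.

Step 1
Reactants: 1 2-(1-methylimidazol-5-yl)acetic acid; 2 2,4-dimethoxybenzylamine
Product: 4 N-(2,4-dimethoxybenzyl)-2-(1-methylimidazol-5-yl)acetamide, via acyl imidazolide 3 (not isolated)
Conditions: 1,1'-carbonyldiimidazole (1.1 equiv), DMF, rt; then 2 (1.05 equiv), rt
Reagents that add atoms: none
Why: Amide formation through an acyl imidazolide activates the acid under neutral conditions that tolerate the basic imidazole ring, and the unhindered primary amine then displaces imidazole; no stereocentre is formed.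

Step 2
Reactants: 5 2-(6-bromo-1H-indol-3-yl)acetic acid
Product: 7 2-[6-bromo-1-(tert-butoxycarbonyl)indol-3-yl]acetic acid, via dilithium indolide carboxylate 6 (not isolated)
Conditions: LiN(SiMe3)2 (2.2 equiv), THF, −78 °C; Boc2O (1.05 equiv), −78 to 0 °C; cold 1 M HCl to pH 3
Reagents that add atoms: di-tert-butyl dicarbonate, CC(C)(C)OC(=O)OC(=O)OC(C)(C)C
Why: In this N-acylation of an indolyl anion the silylamide removes only the CO2H and N–H protons (no bromine–lithium exchange), the indolide nitrogen is the better nucleophile for Boc2O, and any mixed anhydride at the carboxylate is hydrolysed on work-up.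

Step 3
Reactants: 4 N-(2,4-dimethoxybenzyl)-2-(1-methylimidazol-5-yl)acetamide; 7 2-[6-bromo-1-(tert-butoxycarbonyl)indol-3-yl]acetic acid
Product: 10 N-(2,4-dimethoxybenzyl)-N-[2-(1-methylimidazol-5-yl)acetyl]-2-[6-bromo-1-(tert-butoxycarbonyl)indol-3-yl]acetamide, via acid chloride 8 (not isolated), via lithium amidate 9 (not isolated)
Conditions: 7 (1.2 equiv), 1-chloro-N,N,2-trimethylprop-1-en-1-amine (1.15 equiv), CH2Cl2, 0 °C, then THF; 4, LiN(SiMe3)2 (1.05 equiv), THF, −78 °C, cannulated into 8 at −78 °C; pH 7 phosphate buffer
Reagents that add atoms: none
Why: In this N-acylation of a lithium amidate with an acid chloride (acyclic imide synthesis) the chloroenamine makes 8 without HCl, so the Boc group is safe, and adding the amidate to excess 8 at low temperature keeps the acidic product away from unreacted base, which should suppress ketene formation and C-acylation.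

Step 4
Reactants: 10 N-(2,4-dimethoxybenzyl)-N-[2-(1-methylimidazol-5-yl)acetyl]-2-[6-bromo-1-(tert-butoxycarbonyl)indol-3-yl]acetamide
Product: 13 tert-butyl 6-bromo-3-[1-(2,4-dimethoxybenzyl)-4-(1-methylimidazol-5-yl)-2,5-dioxo-2,5-dihydropyrrol-3-yl]indole-1-carboxylate, via dilithium bis-enolate 11 (not isolated), via succinimide 12 (not isolated)
Conditions: LiN(SiMe3)2 (2.2 equiv), THF–DMPU 9:1, 5 mM, −78 °C; divided cell (fine glass frit), RVC anode, n-Bu4NI (0.5 equiv), n-Bu4NPF6 (0.1 M), constant current, 2.2 F/mol, −40 °C; LiN(SiMe3)2 (2.2 equiv), further 2.2 F/mol, −40 to 0 °C; catholyte: Pt, n-Bu4NPF6, t-BuOH, THF; aq NH4Cl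
Reagents that add atoms: none
Why: Proposed new method: LiN(SiMe3)2 turns the two heteroaryl-activated CH2 groups of 10 into bis-enolate 11, and iodine made from iodide at the anode (expected to form roughly one volt below the oxidation onset of the Boc-indole, imidazole and dimethoxyphenyl rings) removes one electron from, or iodinates, one enolate carbon, which then bonds to the second enolate carbon to give succinimide 12. Both atoms of the accepting enolate C=C end up inside the new five-membered ring, so the closure is 5-endo-trig on the radical path, the same geometry as the well-known closure of carbamoylmethyl radicals onto enamides, and 5-(enolendo)-exo-tet on the iodide-displacement path, which is the poorer geometry and is therefore not relied upon. The second charge of base re-enolises 12, whose dienolate is simply the two-electron-reduced form of the maleimide and so should give up two further electrons at very low potential (or pass through alpha-iodination and loss of HI) to give 13, where the sequence stops because no enolisable hydrogen is left. The closest known reaction types are the closure of tethered bis-enolates with I2, Fe(acac)3 or CuCl2 and the halide-mediated anodic dehydrodimerisation of malonate-type CH acids, and what is new is running ring closure and dehydrogenation anodically on a heteroaryl-substituted acyclic imide. Cross-coupling instead of homodimerisation is secured by the N1 tether and the 5 mM dilution, C- over O-closure by the soft radical path, and the productive rotamer by the ortho-substituted N-benzyl group (allylic strain turns both enolate carbons away from it and towards each other) and by DMPU, which breaks O–Li–O chelates that would hold them apart. The two stereocentres of 12 need no control because both vanish in 13, and the divided cell keeps the reducible aryl bromide, iodine and 13 away from the cathode.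

Step 5
Reactants: 13 tert-butyl 6-bromo-3-[1-(2,4-dimethoxybenzyl)-4-(1-methylimidazol-5-yl)-2,5-dioxo-2,5-dihydropyrrol-3-yl]indole-1-carboxylate
Product: 15 didemnimide D, via Boc-free maleimide 14 (not isolated)
Conditions: TFA–anisole 10:1, rt, then 70 °C, dark; aq NaHCO3
Reagents that add atoms: none
Why: In this SN1-type acidolysis the Boc carbamate is lost at room temperature, and on warming the 2,4-dimethoxybenzyl cation leaves the protonated imide and is captured by anisole in a Friedel–Crafts alkylation, while the protonated imidazole, the acceptor-substituted indole and the aryl bromide are inert to TFA.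

Compound list
1 | 2-(1-methylimidazol-5-yl)acetic acid | Cn1cncc1CC(=O)O | starting material
2 | 2,4-dimethoxybenzylamine | NCc1ccc(OC)cc1OC | starting material
3 | 1-(imidazol-1-yl)-2-(1-methylimidazol-5-yl)ethanone (acyl imidazolide) | Cn1cncc1CC(=O)n1ccnc1 | intermediate
4 | N-(2,4-dimethoxybenzyl)-2-(1-methylimidazol-5-yl)acetamide | Cn1cncc1CC(=O)NCc1ccc(OC)cc1OC | intermediate
5 | 2-(6-bromo-1H-indol-3-yl)acetic acid | OC(=O)Cc1c[nH]c2cc(Br)ccc12 | starting material
6 | dilithium salt of 5 (indolide carboxylate) | [Li+].[Li+].[O-]C(=O)Cc1c[n-]c2cc(Br)ccc12 | intermediate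
7 | 2-[6-bromo-1-(tert-butoxycarbonyl)indol-3-yl]acetic acid | OC(=O)Cc1cn(C(=O)OC(C)(C)C)c2cc(Br)ccc12 | intermediate
8 | 2-[6-bromo-1-(tert-butoxycarbonyl)indol-3-yl]acetyl chloride | ClC(=O)Cc1cn(C(=O)OC(C)(C)C)c2cc(Br)ccc12 | intermediate
9 | lithium amidate of 4 | [Li+].Cn1cncc1CC(=O)[N-]Cc1ccc(OC)cc1OC | intermediate
10 | N-(2,4-dimethoxybenzyl)-N-[2-(1-methylimidazol-5-yl)acetyl]-2-[6-bromo-1-(tert-butoxycarbonyl)indol-3-yl]acetamide | O=C(Cc1cncn1C)N(Cc1ccc(OC)cc1OC)C(=O)Cc1cn(C(=O)OC(C)(C)C)c2cc(Br)ccc12 | intermediate
11 | dilithium bis-enolate of 10 (enolate geometry not defined) | [Li+].[Li+].[O-]C(=Cc1cncn1C)N(Cc1ccc(OC)cc1OC)C([O-])=Cc1cn(C(=O)OC(C)(C)C)c2cc(Br)ccc12 | intermediate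
12 | tert-butyl 6-bromo-3-[1-(2,4-dimethoxybenzyl)-4-(1-methylimidazol-5-yl)-2,5-dioxopyrrolidin-3-yl]indole-1-carboxylate (racemic, cis/trans not defined, both centres erased in 13) | Cn1cncc1C1C(c2cn(C(=O)OC(C)(C)C)c3cc(Br)ccc23)C(=O)N(Cc2ccc(OC)cc2OC)C1=O | intermediate
13 | tert-butyl 6-bromo-3-[1-(2,4-dimethoxybenzyl)-4-(1-methylimidazol-5-yl)-2,5-dioxo-2,5-dihydropyrrol-3-yl]indole-1-carboxylate | Cn1cncc1C1=C(c2cn(C(=O)OC(C)(C)C)c3cc(Br)ccc23)C(=O)N(Cc2ccc(OC)cc2OC)C1=O | intermediate
14 | 3-(6-bromo-1H-indol-3-yl)-1-(2,4-dimethoxybenzyl)-4-(1-methylimidazol-5-yl)pyrrole-2,5-dione | Cn1cncc1C1=C(c2c[nH]c3cc(Br)ccc23)C(=O)N(Cc2ccc(OC)cc2OC)C1=O | intermediate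
15 | didemnimide D, 3-(6-bromo-1H-indol-3-yl)-4-(1-methylimidazol-5-yl)pyrrole-2,5-dione | Cn1cncc1C1=C(c2c[nH]c3cc(Br)ccc23)C(=O)NC1=O | target

Total step count: 5. Longest linear sequence: 4 steps (5 to 7 to 10 to 13 to 15; the branch from 1 is equally long).

Steps most likely to fail

1. **Step 4.**
   - What may go wrong: ring closure through an enolate oxygen instead of carbon; cleavage of the acyclic imide by ketene loss from a mono-enolate; intermolecular coupling; passivation of the anode by lithium salts.
   - Fallback (known chemistry): it sets out from 1 and rejoins at 15. Imidazolide 3, made from 1 as in step 1, is quenched with ammonia in methanol to give 2-(1-methylimidazol-5-yl)acetamide F1. Purchased 6-bromoindole F2 is acylated at C3 with oxalyl chloride in Et2O to 2-(6-bromo-1H-indol-3-yl)-2-oxoacetyl chloride F3. Methanol converts this into methyl 2-(6-bromo-1H-indol-3-yl)-2-oxoacetate F4. KOt-Bu in THF (0 °C to rt, acidic quench) then condenses the acetamide CH2 of F1 with the ketone of F4 and closes the imide on the ester. This is a Knoevenagel-type condensation and lactamisation that is established for 3,4-diarylmaleimides. C3=C4 then arises from a nucleophile–electrophile pair instead of an oxidative union, and 15 is reached directly.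

2. **Step 3.**
   - What may go wrong: proton transfer from the acid chloride or from the product to the amidate (ketene formation, stalled conversion, C-acylation); hydrolytic cleavage of the acyclic imide during work-up.
   - Fallback: it sets out from 4 and rejoins at 10. Amide 4 is silylated with Me3SiCl and Et3N in CH2Cl2 to N-(2,4-dimethoxybenzyl)-N-trimethylsilyl-2-(1-methylimidazol-5-yl)acetamide F5. This neutral nitrogen nucleophile is acylated by acid chloride 8 in toluene (rt to 50 °C) with loss of the silyl group. No strong base ever meets 8 or 10, and an aqueous work-up can be avoided.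

3. **Step 5.**
   - What may go wrong: sluggish departure of the benzyl group from the weakly basic imide; re-alkylation of the indole ring by the benzylic cation.
   - Fallback: it sets out from 13 and rejoins at 15. KOH in aqueous EtOH at reflux removes the carbamate and opens the imide to the dicarboxylate. Acidification to about pH 4 closes this to 3-(6-bromo-1H-indol-3-yl)-4-(1-methylimidazol-5-yl)furan-2,5-dione F6. Heating F6 with NH4OAc (melt, 140 °C) installs the free NH and gives 15.

Further compounds
F1 | step 4 | 2-(1-methylimidazol-5-yl)acetamide | Cn1cncc1CC(N)=O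
F2 | step 4 | 6-bromoindole (purchased co-reactant) | Brc1ccc2cc[nH]c2c1
F3 | step 4 | 2-(6-bromo-1H-indol-3-yl)-2-oxoacetyl chloride | O=C(Cl)C(=O)c1c[nH]c2cc(Br)ccc12
F4 | step 4 | methyl 2-(6-bromo-1H-indol-3-yl)-2-oxoacetate | COC(=O)C(=O)c1c[nH]c2cc(Br)ccc12
F5 | step 3 | N-(2,4-dimethoxybenzyl)-N-trimethylsilyl-2-(1-methylimidazol-5-yl)acetamide | Cn1cncc1CC(=O)N(Cc1ccc(OC)cc1OC)[Si](C)(C)C
F6 | step 5 | 3-(6-bromo-1H-indol-3-yl)-4-(1-methylimidazol-5-yl)furan-2,5-dione | Cn1cncc1C1=C(c2c[nH]c3cc(Br)ccc23)C(=O)OC1=O
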